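## Retrosynthetic overview

1. Germacrane numbering is used: ring C1–C10 with the enal C1=C10–C14, the allylic alcohol C15 on C4=C5, the ester on C8, and the lactone ring O–C12(=O)–C11(=C13)–C7–C6. The ten-membered ring is closed last, at C1=C10, by ring-closing metathesis; C4=C5 comes from a Wittig reaction on a C5 aldehyde.
2. The α-methylene-γ-butyrolactone is disconnected at O–C6 and C11–C12 into CO2, an alkenyl iodide at C11 and a terminal C5–C6 epoxide. The forward reaction is an electroreductive carboxylation whose carboxylate opens the epoxide in the same cell.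
3. Enabling feature: the O–C12(=O) unit of the lactone is one intact CO2 molecule, C11 is a 1,1-disubstituted vinyl carbon (so it can be an alkenyl iodide), and C6 lies 1,3 to C11 next to C5, a carbon that has to be functionalised anyway. C5–C6 can therefore be an epoxide that the new carboxylate opens 5-exo with inversion.
4. The C6/C7/C8 triad is set on a temporary butenolide ring (O8–C8–C7=C6–C5=O) made from (R)-epichlorohydrin: cuprate addition trans to C9, enolate hydroxylation trans to C11, then reductive ring opening with inversion at C6 to the epoxide.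
5. Order of ring formation: temporary butenolide (steps 2–3, opened in step 8), then the α-methylene lactone (step 10), then the ten-membered carbocycle (step 15).

Key step: step 10

Remarks: Compounds 1, 2, 6, 11, 19 and 23 are taken to be catalogue chemicals. Metal enolates, alkoxides and catalyst-bound species are treated as forms of the numbered compounds; the two Grignard reagents made in the flask are numbered.

## Route

Step 1
Reactants: 1 (R)-epichlorohydrin; 2 2-bromo-3,3-diethoxyprop-1-ene
Product: 5 (R)-2-[2-(diethoxymethyl)prop-2-en-1-yl]oxirane, via Grignard reagent 3 (not isolated), via chlorohydrin 4 (not isolated)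
Conditions: 2, Mg, THF, rt; CuI (10 mol %), 1, −30 → 0 °C; then NaOH (powder), Et2O, rt
Reagents that add atoms: none
Why: Copper-catalysed Grignard opening of the epoxide at its terminal carbon and base-induced closure of the chlorohydrin (epichlorohydrin homologation) should carry the stereocentre of 1 unchanged into C8, because no bond at that carbon is broken.

Step 2
Reactants: 5 epoxide; 6 (phenylselanyl)acetic acid
Product: 8 (5R)-5-[2-(diethoxymethyl)prop-2-en-1-yl]-3-(phenylselanyl)oxolan-2-one (C3 epimers), via hydroxy acid 7 (not isolated)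
Conditions: 6, LDA (2.1 equiv), THF, −78 → 0 °C; 5, 0 °C → rt; AcOH; then PPTS (cat.), PhMe, 50 °C
Reagents that add atoms: none
Why: Alkylation of the acid dianion at the terminal epoxide carbon and lactonisation of the γ-hydroxy acid should give the α-selanyl butanolide with C8 untouched; the C6 epimers are of no consequence.

Step 3
Reactants: 8 selanyl lactone
Product: 10 (R)-5-[2-(diethoxymethyl)prop-2-en-1-yl]furan-2(5H)-one, via selenoxide 9 (not isolated)
Conditions: H2O2 (aq), pyridine, CH2Cl2, 0 °C → rt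
Reagents that add atoms: none
Why: Selenoxide syn-elimination can only use the C7 hydrogens and should therefore give the endocyclic butenolide.

Step 4
Reactants: 10 butenolide; 11 (1-bromoethenyl)trimethylsilane
Product: 13 (4S,5R)-5-[2-(diethoxymethyl)prop-2-en-1-yl]-4-[1-(trimethylsilyl)ethenyl]oxolan-2-one, via Grignard reagent 12 (not isolated)
Conditions: 11, Mg, THF, reflux; CuBr·SMe2 (10 mol %), THF, −78 °C; 10, −78 → −40 °C; then H2O
Reagents that add atoms: none
Why: Copper-catalysed conjugate addition of the alkenyl Grignard reagent should occur anti to the C8 side chain, which shields one face of the planar butenolide, and so set C7 trans to C8.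

Step 5
Reactants: 13 lactone
Product: 14 (3S,4S,5R)-5-[2-(diethoxymethyl)prop-2-en-1-yl]-3-hydroxy-4-[1-(trimethylsilyl)ethenyl]oxolan-2-one
Conditions: KHMDS, THF, −78 °C; 3-phenyl-2-(phenylsulfonyl)oxaziridine, −78 °C; then AcOH
Reagents that add atoms: 3-phenyl-2-(phenylsulfonyl)oxaziridine, O1C(c2ccccc2)N1S(=O)(=O)c1ccccc1
Why: Davis hydroxylation of the potassium lactone enolate should take place anti to the bulky neighbouring C7 substituent and set C6 trans to it.

Step 6
Reactants: 14 hydroxy lactone
Product: 15 (3S,4S,5R)-5-[2-(diethoxymethyl)prop-2-en-1-yl]-3-hydroxy-4-(1-iodoethenyl)oxolan-2-one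
Conditions: NIS, MeCN/ClCH2CN 4:1, rt, dark
Reagents that add atoms: N-iodosuccinimide, O=C1CCC(=O)N1I
Why: Ipso-iododesilylation of the vinylsilane is driven by β-silyl stabilisation of the cationic intermediate and should leave the inductively deactivated 2-(dialkoxymethyl)allyl olefin alone.

Step 7
Reactants: 15 hydroxy lactone
Product: 16 (3S,4R,5R)-5-[2-(diethoxymethyl)prop-2-en-1-yl]-4-(1-iodoethenyl)-2-oxooxolan-3-yl methanesulfonate
Conditions: MsCl, Et3N, CH2Cl2, −20 °C
Reagents that add atoms: methanesulfonyl chloride, CS(=O)(=O)Cl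
Why: O-Sulfonylation of the secondary alcohol breaks only the O–H bond, so C6 keeps its configuration.

Step 8
Reactants: 16 mesylate
Product: 18 (3R,4R)-6-(diethoxymethyl)-2-iodo-3-[(2R)-oxiran-2-yl]hepta-1,6-dien-4-ol, via hydroxy mesylate 17 (not isolated)
Conditions: LiBH4, THF, 0 °C; then K2CO3, MeOH, 0 °C → rt
Reagents that add atoms: none
Why: Borohydride reduction of the lactone and Williamson closure of the primary alkoxide onto the adjacent mesylate (the route from α-sulfonyloxy esters to epoxides) should give the terminal epoxide with inversion at C6, three-membered ring closure being faster than oxetane formation from the C8 hydroxyl.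

Step 9
Reactants: 18 epoxy alcohol; 19 (S)-2-methylbutanoic acid
Product: 20 (3R,4R)-6-(diethoxymethyl)-2-iodo-3-[(2R)-oxiran-2-yl]hepta-1,6-dien-4-yl (2S)-2-methylbutanoate
Conditions: 19, EDC·HCl, DMAP (cat.), CH2Cl2, 0 °C → rt
Reagents that add atoms: none
Why: Steglich esterification acylates the only free hydroxyl and installs the ester of the target, while the epoxide and the alkenyl iodide are inert.

Step 10
Reactants: 20 epoxy alkenyl iodide
Product: 22 (1R)-3-(diethoxymethyl)-1-[(2S,3R)-2-(hydroxymethyl)-4-methylidene-5-oxooxolan-3-yl]but-3-en-1-yl (2S)-2-methylbutanoate, via magnesium acrylate 21 (not isolated)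
Conditions: NiBr2(bpy) (10 mol %), CO2 (1 atm), nBu4NBF4, DMF, undivided cell, Mg anode, carbon-felt cathode, constant current (2.2 F/mol), 0 °C → rt; then 40 °C; H2O
Reagents that add atoms: carbon dioxide, O=C=O
Why: Proposed new method: cathodically generated zerovalent nickel inserts into the C11–I bond, the alkenylnickel is reduced and captures CO2 at C11 (C11–C12 bond), and the magnesium acrylate 21, formed with Mg2+ from the anode, opens the Mg2+-activated epoxide at C6 (O–C6 bond), so that the O–C(=O) unit of the lactone is the intact CO2 molecule. The closest known reaction types are the nickel-catalysed electroreductive carboxylation of alkenyl halides with a sacrificial magnesium anode and the lactonisation of 4,5-epoxy carboxylates; running both in one cell is the new element. The butyrolactone closes in the 5-exo-tet mode at the internal epoxide carbon, which is 1,3 to C11, in preference to 6-endo attack at the terminal carbon C5. No new stereocentre is created: C6 is inverted by backside attack anti to the epoxide oxygen, so the epoxide configuration set in step 8 becomes the trans C6/C7 ring fusion, while C7, C8 and the ester stereocentre are untouched. The step needs chemoselectivity for the C–I bond over the epoxide, ester and acetal, which the mild potential of the nickel mediator and the absence of any allylic leaving group should secure, and regioselectivity for C6 over C5, which the five-membered transition state should secure.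

Step 11
Reactants: 23 5-bromopent-1-ene
Product: 24 (pent-4-en-1-yl)triphenylphosphonium bromide
Conditions: PPh3, MeCN, reflux
Reagents that add atoms: triphenylphosphine, c1ccc(cc1)P(c1ccccc1)c1ccccc1
Why: SN2 alkylation of the phosphine by the primary bromide gives the phosphonium salt.

Step 12
Reactants: 24 phosphonium bromide
Product: 26 2-(triphenylphosphoranylidene)hex-5-enal, via non-stabilised ylide 25 (not isolated)
Conditions: n-BuLi, THF, −78 → 0 °C; HCO2Et, 0 °C → rt
Reagents that add atoms: ethyl formate, CCOC=O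
Why: C-Formylation of the phosphorus ylide with ethyl formate, the released ethoxide removing the remaining α-proton, should give the formyl-stabilised ylide (acylation of a Wittig ylide).

Step 13
Reactants: 22 hydroxy lactone
Product: 27 (1R)-3-(diethoxymethyl)-1-[(2S,3R)-2-formyl-4-methylidene-5-oxooxolan-3-yl]but-3-en-1-yl (2S)-2-methylbutanoate
Conditions: DMP, CH2Cl2, 0 °C → rt
Reagents that add atoms: none
Why: Dess–Martin oxidation converts the primary alcohol into the aldehyde under near-neutral conditions that should spare the exo-methylene lactone, the acetal and the α-stereocentre.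

Step 14
Reactants: 27 aldehyde; 26 formyl ylide
Product: 28 (1R)-3-(diethoxymethyl)-1-{(2R,3R)-2-[(1E)-2-formylhexa-1,5-dien-1-yl]-4-methylidene-5-oxooxolan-3-yl}but-3-en-1-yl (2S)-2-methylbutanoate
Conditions: 26, PhMe, 70 °C
Reagents that add atoms: none
Why: Wittig olefination with the stabilised ylide should give the (E)-2-alkyl enal, with C15 trans to C6, which is the C4=C5 geometry of the target.

Step 15
Reactants: 28 triene lactone
Product: 29 (3aR,4R,6E,10E,11aR)-6-(diethoxymethyl)-10-formyl-3-methylidene-2-oxo-2,3,3a,4,5,8,9,11a-octahydrocyclodeca[b]furan-4-yl (2S)-2-methylbutanoate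
Conditions: second-generation Hoveyda–Grubbs catalyst (10 mol %), PhMe (0.001 M), 80 °C, Ar purge
Reagents that add atoms: none
Why: Ring-closing metathesis of the terminal vinyl group with the 1,1-disubstituted olefin expels ethylene, ring strain should favour the ring-cis olefin (C2 and C9 cis, the E-configured C1=C10 bond of the target), and closure onto C13 would require a bridgehead olefin.

Step 16
Reactants: 29 macrocyclic enal
Product: 30 (3aR,4R,6E,10E,11aR)-6-(diethoxymethyl)-10-(hydroxymethyl)-3-methylidene-2-oxo-2,3,3a,4,5,8,9,11a-octahydrocyclodeca[b]furan-4-yl (2S)-2-methylbutanoate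
Conditions: NaBH4, CeCl3·7H2O, MeOH, −78 °C
Reagents that add atoms: none
Why: Luche reduction should reduce the enal carbonyl in the 1,2-sense at low temperature before the exo-methylene lactone, the ester or the acetal react.

Step 17
Reactants: 30 allylic alcohol
Product: 31 CNP0168859.6, (3aR,4R,6E,10E,11aR)-6-formyl-10-(hydroxymethyl)-3-methylidene-2-oxo-2,3,3a,4,5,8,9,11a-octahydrocyclodeca[b]furan-4-yl (2S)-2-methylbutanoate
Conditions: PPTS (cat.), acetone/H2O 9:1, rt
Reagents that add atoms: water, O
Why: Mild acid-catalysed hydrolysis of the allylic diethyl acetal should unveil the conjugated C14 aldehyde without touching the lactone, the ester or the olefin geometries.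

## Compound list

1 | (R)-epichlorohydrin | ClC[C@H]1CO1 | starting material
2 | 2-bromo-3,3-diethoxyprop-1-ene | C=C(Br)C(OCC)OCC | starting material
3 | (3,3-diethoxyprop-1-en-2-yl)magnesium bromide | C=C([Mg]Br)C(OCC)OCC | intermediate
4 | (R)-1-chloro-4-(diethoxymethyl)pent-4-en-2-ol | C=C(C(OCC)OCC)C[C@@H](O)CCl | intermediate
5 | (R)-2-[2-(diethoxymethyl)prop-2-en-1-yl]oxirane | C=C(C(OCC)OCC)C[C@@H]1CO1 | intermediate
6 | (phenylselanyl)acetic acid | OC(=O)C[Se]c1ccccc1 | starting material
7 | (4R)-6-(diethoxymethyl)-4-hydroxy-2-(phenylselanyl)hept-6-enoic acid | C=C(C(OCC)OCC)C[C@@H](O)CC([Se]c1ccccc1)C(=O)O | intermediate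
8 | (5R)-5-[2-(diethoxymethyl)prop-2-en-1-yl]-3-(phenylselanyl)oxolan-2-one | C=C(C(OCC)OCC)C[C@@H]1CC([Se]c2ccccc2)C(=O)O1 | intermediate
9 | (5R)-5-[2-(diethoxymethyl)prop-2-en-1-yl]-3-(phenylseleninyl)oxolan-2-one | C=C(C(OCC)OCC)C[C@@H]1CC([Se](=O)c2ccccc2)C(=O)O1 | intermediate
10 | (R)-5-[2-(diethoxymethyl)prop-2-en-1-yl]furan-2(5H)-one | C=C(C(OCC)OCC)C[C@@H]1C=CC(=O)O1 | intermediate
11 | (1-bromoethenyl)trimethylsilane | C=C(Br)[Si](C)(C)C | starting material
12 | [1-(trimethylsilyl)ethenyl]magnesium bromide | C=C([Mg]Br)[Si](C)(C)C | intermediate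
13 | (4S,5R)-5-[2-(diethoxymethyl)prop-2-en-1-yl]-4-[1-(trimethylsilyl)ethenyl]oxolan-2-one | C=C(C(OCC)OCC)C[C@@H]1[C@@H](C(=C)[Si](C)(C)C)CC(=O)O1 | intermediate
14 | (3S,4S,5R)-5-[2-(diethoxymethyl)prop-2-en-1-yl]-3-hydroxy-4-[1-(trimethylsilyl)ethenyl]oxolan-2-one | C=C(C(OCC)OCC)C[C@@H]1[C@@H](C(=C)[Si](C)(C)C)[C@H](O)C(=O)O1 | intermediate
15 | (3S,4S,5R)-5-[2-(diethoxymethyl)prop-2-en-1-yl]-3-hydroxy-4-(1-iodoethenyl)oxolan-2-one | C=C(C(OCC)OCC)C[C@@H]1[C@@H](C(I)=C)[C@H](O)C(=O)O1 | intermediate
16 | (3S,4R,5R)-5-[2-(diethoxymethyl)prop-2-en-1-yl]-4-(1-iodoethenyl)-2-oxooxolan-3-yl methanesulfonate | C=C(C(OCC)OCC)C[C@@H]1[C@@H](C(I)=C)[C@H](OS(C)(=O)=O)C(=O)O1 | intermediate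
17 | (2S,3R,4R)-6-(diethoxymethyl)-1,4-dihydroxy-3-(1-iodoethenyl)hept-6-en-2-yl methanesulfonate | C=C(C(OCC)OCC)C[C@@H](O)[C@@H](C(I)=C)[C@H](OS(C)(=O)=O)CO | intermediate
18 | (3R,4R)-6-(diethoxymethyl)-2-iodo-3-[(2R)-oxiran-2-yl]hepta-1,6-dien-4-ol | C=C(C(OCC)OCC)C[C@@H](O)[C@@H](C(I)=C)[C@@H]1CO1 | intermediate
19 | (S)-2-methylbutanoic acid | CC[C@H](C)C(=O)O | starting material
20 | (3R,4R)-6-(diethoxymethyl)-2-iodo-3-[(2R)-oxiran-2-yl]hepta-1,6-dien-4-yl (2S)-2-methylbutanoate | C=C(C(OCC)OCC)C[C@@H](OC(=O)[C@@H](C)CC)[C@@H](C(I)=C)[C@@H]1CO1 | intermediate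
21 | iodomagnesium (3R,4R)-6-(diethoxymethyl)-2-methylidene-4-{[(2S)-2-methylbutanoyl]oxy}-3-[(2R)-oxiran-2-yl]hept-6-enoate | C=C(C(OCC)OCC)C[C@@H](OC(=O)[C@@H](C)CC)[C@@H](C(=C)C(=O)[O-])[C@@H]1CO1.[Mg+2].[I-] | intermediate
22 | (1R)-3-(diethoxymethyl)-1-[(2S,3R)-2-(hydroxymethyl)-4-methylidene-5-oxooxolan-3-yl]but-3-en-1-yl (2S)-2-methylbutanoate | C=C1C(=O)O[C@H](CO)[C@H]1[C@H](OC(=O)[C@@H](C)CC)CC(=C)C(OCC)OCC | intermediate
23 | 5-bromopent-1-ene | C=CCCCBr | starting material
24 | (pent-4-en-1-yl)triphenylphosphonium bromide | C=CCCC[P+](c1ccccc1)(c1ccccc1)c1ccccc1.[Br-] | intermediate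
25 | (pent-4-en-1-ylidene)triphenylphosphorane | C=CCCC=P(c1ccccc1)(c1ccccc1)c1ccccc1 | intermediate
26 | 2-(triphenylphosphoranylidene)hex-5-enal | C=CCCC(C=O)=P(c1ccccc1)(c1ccccc1)c1ccccc1 | intermediate
27 | (1R)-3-(diethoxymethyl)-1-[(2S,3R)-2-formyl-4-methylidene-5-oxooxolan-3-yl]but-3-en-1-yl (2S)-2-methylbutanoate | C=C1C(=O)O[C@H](C=O)[C@H]1[C@H](OC(=O)[C@@H](C)CC)CC(=C)C(OCC)OCC | intermediate
28 | (1R)-3-(diethoxymethyl)-1-{(2R,3R)-2-[(1E)-2-formylhexa-1,5-dien-1-yl]-4-methylidene-5-oxooxolan-3-yl}but-3-en-1-yl (2S)-2-methylbutanoate | C=C1C(=O)O[C@H](/C=C(/C=O)CCC=C)[C@H]1[C@H](OC(=O)[C@@H](C)CC)CC(=C)C(OCC)OCC | intermediate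
29 | (3aR,4R,6E,10E,11aR)-6-(diethoxymethyl)-10-formyl-3-methylidene-2-oxo-2,3,3a,4,5,8,9,11a-octahydrocyclodeca[b]furan-4-yl (2S)-2-methylbutanoate | C=C1C(=O)O[C@@H]2/C=C(/C=O)CC/C=C(/C(OCC)OCC)C[C@@H](OC(=O)[C@@H](C)CC)[C@@H]12 | intermediate
30 | (3aR,4R,6E,10E,11aR)-6-(diethoxymethyl)-10-(hydroxymethyl)-3-methylidene-2-oxo-2,3,3a,4,5,8,9,11a-octahydrocyclodeca[b]furan-4-yl (2S)-2-methylbutanoate | C=C1C(=O)O[C@@H]2/C=C(/CO)CC/C=C(/C(OCC)OCC)C[C@@H](OC(=O)[C@@H](C)CC)[C@@H]12 | intermediate
31 | CNP0168859.6, (3aR,4R,6E,10E,11aR)-6-formyl-10-(hydroxymethyl)-3-methylidene-2-oxo-2,3,3a,4,5,8,9,11a-octahydrocyclodeca[b]furan-4-yl (2S)-2-methylbutanoate | C=C1C(=O)O[C@@H]2/C=C(/CO)CC/C=C(/C=O)C[C@@H](OC(=O)[C@@H](C)CC)[C@@H]12 | target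

## Step count and risks

Total step count: 17. Longest linear sequence: 15 steps (steps 1–10 and 13–17; steps 11–12 make the ylide).

Steps most likely to fail:

**Step 10 (proposed new method).** The epoxide may be consumed before the carboxylate exists, by iodide/Mg2+ opening to an iodohydrin or by CO2 insertion to a cyclic carbonate. The alkenylnickel may also be protonated instead of carboxylated, or the carboxylate may attack C5 in the 6-endo sense. The fallback uses known chemistry, sets out from 20 and returns at 22. Palladium-catalysed hydroxycarbonylation of the alkenyl iodide (Pd(OAc)2, PPh3, CO 1 atm, H2O, Et3N, DMF, 40 °C) would give (3R,4R)-6-(diethoxymethyl)-2-methylidene-4-{[(2S)-2-methylbutanoyl]oxy}-3-[(2R)-oxiran-2-yl]hept-6-enoic acid F1. Camphorsulfonic acid (cat.) in CH2Cl2 at 0 °C would then close the lactone by 5-exo epoxide opening with inversion at C6 and give 22. This replaces CO2 by CO and water and separates the two bond formations.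

**Step 15.** Closure onto the hindered 1,1-disubstituted olefin may be slow, so that intermolecular metathesis (dimers, oligomers) and trapping of the ruthenium carbene by the acrylate unit of the lactone take over. The fallback sets out from 28 and returns at 29. Conjugate addition of dimethylamine (Me2NH, THF, 0 °C) would mask the exo-methylene group as the Mannich base (1R)-3-(diethoxymethyl)-1-{(2R,3R)-4-[(dimethylamino)methyl]-2-[(1E)-2-formylhexa-1,5-dien-1-yl]-5-oxooxolan-3-yl}but-3-en-1-yl (2S)-2-methylbutanoate F2. Metathesis of its toluenesulfonic acid salt with the catalyst of step 15 would give the macrocyclic amine (3aR,4R,6E,10E,11aR)-6-(diethoxymethyl)-3-[(dimethylamino)methyl]-10-formyl-2-oxo-2,3,3a,4,5,8,9,11a-octahydrocyclodeca[b]furan-4-yl (2S)-2-methylbutanoate F3. Quaternisation with MeI and elimination with NaHCO3 would restore the α-methylene lactone and give 29.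

**Step 14.** The α-branched formyl ylide reacts slowly, so epimerisation at C6 of the α-acyloxy aldehyde or conjugate addition of the ylide to the exo-methylene lactone may compete. The fallback sets out from 27 and returns at 30, bypassing steps 14–16. Hex-5-en-2-one (commercial) would be converted with LDA and PhNTf2 into hexa-1,5-dien-2-yl trifluoromethanesulfonate F4. Nozaki–Hiyama–Kishi coupling of F4 with 27 (CrCl2, NiCl2 cat., DMF) would give (1R)-3-(diethoxymethyl)-1-[(2S,3R)-2-(1-hydroxy-2-methylidenehex-5-en-1-yl)-4-methylidene-5-oxooxolan-3-yl]but-3-en-1-yl (2S)-2-methylbutanoate F5 as both C5 epimers. Rhenium-catalysed 1,3-transposition of the allylic alcohol (Ph3SiOReO3, Et2O, rt; chair transition state with C6 equatorial) would move the hydroxyl to C15 and the olefin to C4=C5, giving (1R)-3-(diethoxymethyl)-1-{(2R,3R)-2-[(1E)-2-(hydroxymethyl)hexa-1,5-dien-1-yl]-4-methylidene-5-oxooxolan-3-yl}but-3-en-1-yl (2S)-2-methylbutanoate F6. Ring-closing metathesis of F6 under the conditions of step 15 would give 30.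

Further compounds
F1 | step 10 | (3R,4R)-6-(diethoxymethyl)-2-methylidene-4-{[(2S)-2-methylbutanoyl]oxy}-3-[(2R)-oxiran-2-yl]hept-6-enoic acid | C=C(C(OCC)OCC)C[C@@H](OC(=O)[C@@H](C)CC)[C@@H](C(=C)C(=O)O)[C@@H]1CO1
F2 | step 15 | (1R)-3-(diethoxymethyl)-1-{(2R,3R)-4-[(dimethylamino)methyl]-2-[(1E)-2-formylhexa-1,5-dien-1-yl]-5-oxooxolan-3-yl}but-3-en-1-yl (2S)-2-methylbutanoate | CN(C)CC1C(=O)O[C@H](/C=C(/C=O)CCC=C)[C@H]1[C@H](OC(=O)[C@@H](C)CC)CC(=C)C(OCC)OCC
F3 | step 15 | (3aR,4R,6E,10E,11aR)-6-(diethoxymethyl)-3-[(dimethylamino)methyl]-10-formyl-2-oxo-2,3,3a,4,5,8,9,11a-octahydrocyclodeca[b]furan-4-yl (2S)-2-methylbutanoate | CN(C)CC1C(=O)O[C@@H]2/C=C(/C=O)CC/C=C(/C(OCC)OCC)C[C@@H](OC(=O)[C@@H](C)CC)[C@@H]12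
F4 | step 14 | hexa-1,5-dien-2-yl trifluoromethanesulfonate | C=CCCC(=C)OS(=O)(=O)C(F)(F)F
F5 | step 14 | (1R)-3-(diethoxymethyl)-1-[(2S,3R)-2-(1-hydroxy-2-methylidenehex-5-en-1-yl)-4-methylidene-5-oxooxolan-3-yl]but-3-en-1-yl (2S)-2-methylbutanoate | C=C1C(=O)O[C@H](C(O)C(=C)CCC=C)[C@H]1[C@H](OC(=O)[C@@H](C)CC)CC(=C)C(OCC)OCC
F6 | step 14 | (1R)-3-(diethoxymethyl)-1-{(2R,3R)-2-[(1E)-2-(hydroxymethyl)hexa-1,5-dien-1-yl]-4-methylidene-5-oxooxolan-3-yl}but-3-en-1-yl (2S)-2-methylbutanoate | C=C1C(=O)O[C@H](/C=C(/CO)CCC=C)[C@H]1[C@H](OC(=O)[C@@H](C)CC)CC(=C)C(OCC)OCC
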